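## Structural features

The target is a 1,4-benzoquinone (ring A). Its C1 carbonyl is flanked by a methyl group on one side and a C20 tetraprenyl chain on the other. The chain is numbered C1 to C16 from the ring, and the oxidised branch carbon on C11 is called C20. C2=C3 and C6=C7 are ordinary E-configured, methyl-branched double bonds, C14=C15 is an isopropylidene end group, and all chain alkenes stand in 1,5-diene spacing. The only stereocentre, C12 (R), is a secondary carbinol that is allylic to C10=C11 and homoallylic to C14=C15, so C10 to C15 form a 1,5-dien-3-ol. At C10=C11 the chain carbon C9 stands cis to the hydroxymethyl carbon C20 and trans to C12 (E by the sequence rule), directly beside the stereocentre. The fragile points are: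
- the quinone (hydrides, bases, nucleophiles, organometallics);
- the doubly activated C1 methylene;
- the C12 carbinol (ionisation under acid, anionic oxy-Cope rearrangement under strong base);
- the polyene (cationic cyclisation).

The real difficulty is the array C10=C11(C20)–C12. It packs an alkene geometry, a carbinol configuration and a 1,3-diol into four carbons, far from ring A and from any other stereocentre, so nothing in the substrate can control them. The key step exploits the fact that C20–C11(=C10)–C12(OH) is, one oxidation level down, the skeleton of a beta-substituted alpha-(1-hydroxyalkyl)acrylate. C10, C11 and C20 map onto the three carbons of a propiolic ester and C12 onto a formyl carbon. The cis relation of C9 and C20 is the one left when a placeholder (iodide) adds to C10 and the aldehyde then enters at C11 from the side of the C10 hydrogen.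

## Logic of the disconnections

**19 to 18.** No carbon–carbon bond is cut. The two carbonyl groups of ring A are traced back to two aryl–OMe groups. The quinone cannot pass through hydride, organoboron, palladium/base or organomagnesium chemistry, so it is unveiled last. The gain is a robust arene for the whole route. The demand is an oxidation that takes the electron-rich arene within minutes at 0 °C in the presence of four alkenes and a free allylic 1,3-diol.

**18 to 17.** The two C20–H bonds are removed, which raises C20 to the ester level. This exposes the acrylate pattern on which the key step rests, and costs no protecting group. The forward step must be a clean 1,2-reduction that leaves C10=C11 and C12 alone.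

**17 to 9 and 15 (through 16).** The sp3–sp2 bond C9–C10 is cut. This separates a stereochemically trivial aryl diene from a small fragment that holds all the difficulty. It avoids the regiochemical ambiguity of an allyl–allyl union at C8–C9, and it uses a bond-forming process that retains alkene geometry. The demands are hydroboration at C8=C9 only, and a coupling base mild enough for a beta-hydroxy ester.

**15 to 11 and 12 (through 13 and 14). Key disconnection.** Two bonds are cut at once, C11–C12 and C10–I, and C10=C11 goes back to the triple bond of 12. C10, C11 and C20 are the three carbons of 12; C12 to C15 with both methyl groups are 11. In one move the stereocentre, the trisubstituted double bond, the 1,3-dioxygenation pattern and the docking point for the chain all disappear, and the remainder has no stereochemical element. The forward step must do three things: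
- place iodine at C10 and C12 at C11 in a fixed trans relation;
- tell the faces of a slim, unbranched formyl group apart by catalyst control alone;
- run cold and without base, so that C14=C15 stays out of conjugation.

In one sentence, the route is an enantioselective three-component coupling of 11, 12 and iodide. That sentence does not describe the customary plans, which bring an alkenyl metal or an olefination reagent to a preformed chain.

**11 to 10.** The formyl C–H/C=O is traced back to a primary carbinol, and no skeletal bond is cut. The demand is a neutral oxidation that does not move the double bond.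

**9 to 8, 7 and 6.** C8=C9 is cut (one-carbon olefination), then the C8–O bond (allylic oxidation of the E-methyl group). This reduces the nine-carbon chain to the commercial ten-carbon geranyl unit. The demand is site selectivity for the terminal isopropylidene group over C2=C3 and the C1 methylene.

**6 to 3 and 4 (through 5).** The aryl–C1 bond is cut, which gives two simple halves. The demand is attack at the primary allylic terminus with retention of the E geometry of C2=C3.

**3 to 2 and 1.** One O–CH3 bond and the C–Br bond are cut. The free phenol of 1 directs the halogen to the only open ortho position, which fixes the 2,6-pattern of ring A.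

## Other disconnections considered

**Alternative 1:** (the first that comes to mind) Cut C11–C12 on the finished chain, between alkenyl iodide A1, which already carries the arene, C1 to C11 and C20, and aldehyde 11. The forward key step is a Nozaki–Hiyama–Kishi addition (CrCl2, cat. NiCl2), or iodine–lithium exchange and addition, to give silyl ether A2.
- This step does not touch the C10=C11 geometry. That geometry must be built beforehand on the long chain by alkyne formation, hydroxymethylation, a syn-hydrometalation that must tell apart two alkyne carbons with nearly equal CH2 substituents, iodination and protection. This adds about five linear steps.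
- The addition has no internal facial bias, and ligand control in chromium additions relies on a steric difference that the unbranched 11 does not offer.
- 11 would also meet Lewis acidic chromium salts at room temperature or a basic alkenyllithium. Both invite enolisation and migration of C14=C15.
- The chosen plan forms the same sigma bond but creates the double bond, its geometry and the docking site in the same event from an alkyne, on a small fragment.

**Alternative 2:** Cut C12–C13 and reconnect O12 to C15, which leads to the bis-allylic ether A3. The forward key step is deprotonation at C12 and a [2,3]-Wittig rearrangement that gives 18 directly.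
- In its favour, the 1,5-dien-3-ol C10 to C15 is the textbook retron. The quaternary C15 also leaves only one side to deprotonate and delivers the prenyl group in linear form.
- C15 bears two methyl groups, so there is no stereocentre from which chirality could be carried. C12 would depend on an external ligand on a configurationally labile allyllithium.
- The alkyllithium base would also find the C1 methylene (benzylic, allylic, next to OMe) and the ring positions ortho to OMe.
- The product alkoxide is an oxy-Cope substrate.
- The C10=C11 geometry and the differentiation of the two CH2O groups remain unsolved problems upstream.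

**Alternative 3:** Cut C10=C11 to a ketone. The partners are the (R)-dioxanone A4 (dihydroxyacetone acetonide prenylated through its RAMP hydrazone) and the ylide from phosphonium salt A5, joined by a Wittig olefination.
- In its favour, C12 would be set by a very reliable hydrazone alkylation.
- The geometry is decided in an early, puckered transition state. There a non-stabilised ylide tends to put its substituent cis to the larger carbonyl flank, the same preference that makes aldehydes give Z-alkenes. That would be cis to C12, the opposite of what is needed. Only product-like allylic strain argues the other way.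
- The basic ylide can enolise the alpha-alkoxy ketone, which would erode C12 and open a beta-elimination path.
- A5 needs terminal cleavage of a farnesyl arene plus three functional group steps, so the linear sequence is longer.

Key step: step 8

Assumption: the sense of induction in step 8 follows the accepted pre-transition-state model of the oxazaborolidinium catalyst (Si-face attack with the catalyst from (S)-diphenylprolinol). If 11 behaved oppositely, the catalyst from (R)-diphenylprolinol would be used with no other change.

## Steps

Step 1
Reactants: 1 4-methoxy-2-methylphenol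
Product: 2 2-bromo-4-methoxy-6-methylphenol
Conditions: NBS (1.0 equiv), MeCN, 0 °C
Reagents that add atoms: N-bromosuccinimide, O=C1CCC(=O)N1Br
Why: Electrophilic aromatic bromination; the free OH is the strongest director, its para position carries OMe and one ortho position carries the methyl group, so only C6 is open.

Step 2
Reactants: 2 2-bromo-4-methoxy-6-methylphenol
Product: 3 1-bromo-2,5-dimethoxy-3-methylbenzene
Conditions: MeI, K2CO3, acetone, reflux
Reagents that add atoms: iodomethane, CI
Why: Williamson ether synthesis; the two methyl ethers mask the quinone through all organometallic and hydride steps.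

Step 3
Reactants: 3 1-bromo-2,5-dimethoxy-3-methylbenzene; 4 geranyl bromide [(2E)-1-bromo-3,7-dimethylocta-2,6-diene]
Product: 6 1-[(2E)-3,7-dimethylocta-2,6-dienyl]-2,5-dimethoxy-3-methylbenzene, via aryl Grignard reagent 5 (not isolated)
Conditions: Mg, THF, reflux; then 4, CuI (5 mol %), THF, 0 °C to rt
Reagents that add atoms: none
Why: Copper-catalysed allylic substitution of an aryl Grignard reagent on a primary allylic bromide; attack at the unhindered CH2 terminus (SN2, not SN2') should keep the E geometry of C2=C3.

Step 4
Reactants: 6 1-[(2E)-3,7-dimethylocta-2,6-dienyl]-2,5-dimethoxy-3-methylbenzene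
Product: 7 (2E,6E)-8-(2,5-dimethoxy-3-methylphenyl)-2,6-dimethylocta-2,6-dien-1-ol
Conditions: SeO2 (0.3 equiv), t-BuOOH (3 equiv), salicylic acid (0.1 equiv), CH2Cl2, 0 °C to rt
Reagents that add atoms: tert-butyl hydroperoxide, CC(C)(C)OO
Why: Catalytic SeO2 allylic oxidation (ene reaction, then [2,3]-sigmatropic shift) prefers the most electron-rich and least hindered isopropylidene end and takes the methyl group trans to the chain, which makes C8 the CH2OH carbon on an E-configured C6=C7.

Step 5
Reactants: 7 (2E,6E)-8-(2,5-dimethoxy-3-methylphenyl)-2,6-dimethylocta-2,6-dien-1-ol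
Product: 8 (2E,6E)-8-(2,5-dimethoxy-3-methylphenyl)-2,6-dimethylocta-2,6-dienal
Conditions: MnO2 (15 equiv), CH2Cl2, rt
Reagents that add atoms: none
Why: MnO2 oxidises allylic alcohols selectively, stops at the enal and leaves the E geometry and the arene untouched.

Step 6
Reactants: 8 (2E,6E)-8-(2,5-dimethoxy-3-methylphenyl)-2,6-dimethylocta-2,6-dienal
Product: 9 1-[(2E,6E)-3,7-dimethylnona-2,6,8-trienyl]-2,5-dimethoxy-3-methylbenzene
Conditions: Ph3PCH3Br, NaN(SiMe3)2, THF, 0 °C; then 8, −78 °C to rt
Reagents that add atoms: methyltriphenylphosphonium bromide, C[P+](c1ccccc1)(c1ccccc1)c1ccccc1.[Br-]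
Why: Wittig methylenation adds C9 by 1,2-attack on the enal; no stereochemical element is created, and C6=C7 is not part of the reacting pi bond.

Step 7
Reactants: 10 4-methylpent-3-en-1-ol
Product: 11 4-methylpent-3-enal
Conditions: 2-iodoxybenzoic acid (IBX, 1.3 equiv), DMSO, rt; used at once as a pentane/CH2Cl2 solution
Reagents that add atoms: none
Why: IBX oxidation runs without base or strong acid, stops at the aldehyde and should leave the beta,gamma double bond out of conjugation; 11 is volatile and labile and is not stored.

Step 8
Reactants: 11 4-methylpent-3-enal; 12 ethyl propiolate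
Product: 15 ethyl (2Z)-2-[(1R)-1-hydroxy-4-methylpent-3-enyl]-3-iodoprop-2-enoate, via silyl iodoallenolate 13 (not isolated), via trimethylsilyl ether 14 (not isolated)
Conditions: 12 (2 equiv), Me3SiI (1.5 equiv), (S)-3,3-diphenyl-1-(2-methylphenyl)tetrahydropyrrolo[1,2-c][1,3,2]oxazaborole·HNTf2 (20 mol %), CH2Cl2, −78 °C; then 1 M HCl, THF, 0 °C
Reagents that add atoms: iodotrimethylsilane, C[Si](C)(C)I
Why: Me3SiI adds in conjugate fashion to 12 and gives the silyl iodoallenolate 13, which attacks the formyl carbon of 11 while 11 is bound to the boron atom of the cationic oxazaborolidinium catalyst (Mukaiyama-type aldol addition); silyl transfer to the aldolate oxygen gives 14 and frees the catalyst, and dilute acid unmasks 15. The closest known reaction type is the catalytic enantioselective three-component beta-iodo Morita–Baylis–Hillman (halo-aldol) coupling of propiolic esters, Me3SiI and aromatic or aliphatic aldehydes, of which this is a plain application. No ring is closed; the bonds formed are C10–I and C11–C12. C12 is controlled by the catalyst alone: the formyl group is fixed by B–O coordination and a formyl C–H···O contact, one aryl group of the diarylprolinol unit covers its Re face, and attack of C11 on the open Si face gives R. The C10=C11 geometry follows from the shape of 13: the nucleophilic pi orbital at C11 lies in the plane that holds the C10–H and C10–I bonds, so the bulky aldehyde–catalyst complex can only come in beside H or beside I and takes the side of H, which puts C12 trans to iodine and iodine cis to the ester (Z). At −78 °C the addition is kinetic and the Z-iodide should not drift to the E-isomer. Beyond this, addition to the formyl group must outrun acid-induced migration of, or HI addition to, the C14=C15 bond of 11; the low temperature, the absence of any base and freshly distilled Me3SiI secure it, and neither partner offers a second reactive site.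

Step 9
Reactants: 9 1-[(2E,6E)-3,7-dimethylnona-2,6,8-trienyl]-2,5-dimethoxy-3-methylbenzene; 15 ethyl (2Z)-2-[(1R)-1-hydroxy-4-methylpent-3-enyl]-3-iodoprop-2-enoate
Product: 17 ethyl (2Z,6E,10E)-12-(2,5-dimethoxy-3-methylphenyl)-2-[(1R)-1-hydroxy-4-methylpent-3-enyl]-6,10-dimethyldodeca-2,6,10-trienoate, via B-alkyl borane 16 (not isolated)
Conditions: 9, 9-BBN-H (1.1 equiv), THF, 0 °C to rt; then 15, Pd(dppf)Cl2 (5 mol %), AsPh3 (10 mol %), Cs2CO3 (2 equiv), DMF–H2O, rt
Reagents that add atoms: none
Why: 9-BBN-H adds to the only monosubstituted double bond (C8=C9) with boron on the terminal C9. The B-alkyl Suzuki–Miyaura coupling then forms C9–C10 with retention at the alkenyl iodide, so C9 takes the place of iodine cis to the ester. Room temperature and a carbonate base should spare the beta-hydroxy ester and C12.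

Step 10
Reactants: 17 ethyl (2Z,6E,10E)-12-(2,5-dimethoxy-3-methylphenyl)-2-[(1R)-1-hydroxy-4-methylpent-3-enyl]-6,10-dimethyldodeca-2,6,10-trienoate
Product: 18 (2E,6E,10E,12R)-1-(2,5-dimethoxy-3-methylphenyl)-11-(hydroxymethyl)-3,7,15-trimethylhexadeca-2,6,10,14-tetraen-12-ol
Conditions: i-Bu2AlH (4 equiv), CH2Cl2, −78 to −20 °C; aq. potassium sodium tartrate
Reagents that add atoms: none
Why: i-Bu2AlH reduces the unsaturated ester in 1,2-fashion to the allylic alcohol after the first equivalent is taken up by the C12 hydroxyl. C12 and the alkenes are not touched. The descriptor of C10=C11 changes from Z to E only because CH2OH ranks below C12.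

Step 11
Reactants: 18 (2E,6E,10E,12R)-1-(2,5-dimethoxy-3-methylphenyl)-11-(hydroxymethyl)-3,7,15-trimethylhexadeca-2,6,10,14-tetraen-12-ol
Product: 19 2-[(2E,6E,10E,12R)-12-hydroxy-11-(hydroxymethyl)-3,7,15-trimethylhexadeca-2,6,10,14-tetraenyl]-6-methylcyclohexa-2,5-diene-1,4-dione (target)
Conditions: (NH4)2Ce(NO3)6 (2.5 equiv), MeCN–H2O (2:1), 0 °C, 15 min
Reagents that add atoms: water, O
Why: Oxidative demethylation of a 1,4-dimethoxyarene: two one-electron oxidations by tetravalent cerium, each followed by attack of water on the ring carbon and loss of methanol. The electron-rich arene should be consumed much faster than isolated trisubstituted alkenes or alcohols in a short reaction at 0 °C.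

## Compound list

1 | 4-methoxy-2-methylphenol | COc1ccc(O)c(C)c1 | starting material
2 | 2-bromo-4-methoxy-6-methylphenol | COc1cc(C)c(O)c(Br)c1 | intermediate
3 | 1-bromo-2,5-dimethoxy-3-methylbenzene | COc1cc(C)c(OC)c(Br)c1 | intermediate
4 | geranyl bromide, (2E)-1-bromo-3,7-dimethylocta-2,6-diene | CC(C)=CCC/C(C)=C/CBr | starting material
5 | (2,5-dimethoxy-3-methylphenyl)magnesium bromide | COc1cc(C)c(OC)c([Mg]Br)c1 | intermediate
6 | 1-[(2E)-3,7-dimethylocta-2,6-dienyl]-2,5-dimethoxy-3-methylbenzene | CC(C)=CCC/C(C)=C/Cc1cc(OC)cc(C)c1OC | intermediate
7 | (2E,6E)-8-(2,5-dimethoxy-3-methylphenyl)-2,6-dimethylocta-2,6-dien-1-ol | OC/C(C)=C/CC/C(C)=C/Cc1cc(OC)cc(C)c1OC | intermediate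
8 | (2E,6E)-8-(2,5-dimethoxy-3-methylphenyl)-2,6-dimethylocta-2,6-dienal | O=C/C(C)=C/CC/C(C)=C/Cc1cc(OC)cc(C)c1OC | intermediate
9 | 1-[(2E,6E)-3,7-dimethylnona-2,6,8-trienyl]-2,5-dimethoxy-3-methylbenzene | C=C/C(C)=C/CC/C(C)=C/Cc1cc(OC)cc(C)c1OC | intermediate
10 | 4-methylpent-3-en-1-ol | CC(C)=CCCO | starting material
11 | 4-methylpent-3-enal | CC(C)=CCC=O | intermediate
12 | ethyl propiolate | C#CC(=O)OCC | starting material
13 | 1-ethoxy-3-iodo-1-(trimethylsilyloxy)propa-1,2-diene | CCOC(=C=CI)O[Si](C)(C)C | intermediate
14 | ethyl (2Z)-3-iodo-2-[(1R)-4-methyl-1-(trimethylsilyloxy)pent-3-enyl]prop-2-enoate | CC(C)=CC[C@@H](O[Si](C)(C)C)/C(=C/I)C(=O)OCC | intermediate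
15 | ethyl (2Z)-2-[(1R)-1-hydroxy-4-methylpent-3-enyl]-3-iodoprop-2-enoate | CC(C)=CC[C@@H](O)/C(=C/I)C(=O)OCC | intermediate
16 | 9-[(3E,7E)-9-(2,5-dimethoxy-3-methylphenyl)-3,7-dimethylnona-3,7-dienyl]-9-borabicyclo[3.3.1]nonane | C1CC2CCCC(C1)B2CC/C(C)=C/CC/C(C)=C/Cc1cc(OC)cc(C)c1OC | intermediate
17 | ethyl (2Z,6E,10E)-12-(2,5-dimethoxy-3-methylphenyl)-2-[(1R)-1-hydroxy-4-methylpent-3-enyl]-6,10-dimethyldodeca-2,6,10-trienoate | CC(C)=CC[C@@H](O)/C(=C/CC/C(C)=C/CC/C(C)=C/Cc1cc(OC)cc(C)c1OC)C(=O)OCC | intermediate
18 | (2E,6E,10E,12R)-1-(2,5-dimethoxy-3-methylphenyl)-11-(hydroxymethyl)-3,7,15-trimethylhexadeca-2,6,10,14-tetraen-12-ol | CC(C)=CC[C@@H](O)/C(=C/CC/C(C)=C/CC/C(C)=C/Cc1cc(OC)cc(C)c1OC)CO | intermediate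
19 | 2-[(2E,6E,10E,12R)-12-hydroxy-11-(hydroxymethyl)-3,7,15-trimethylhexadeca-2,6,10,14-tetraenyl]-6-methylcyclohexa-2,5-diene-1,4-dione | CC(C)=CC[C@@H](O)/C(=C/CC/C(C)=C/CC/C(C)=C/CC1=CC(=O)C=C(C)C1=O)CO | target

## Step count and least certain steps

Total step count: 11. Longest linear sequence: 9 steps (steps 1, 2, 3, 4, 5, 6, 9, 10, 11). Steps 7 and 8 form the short second branch.

**Step 8 (key step).** The most likely failure is erosion of facial selectivity, because the slim, unbranched formyl group of 11 gives the catalyst pocket little to grip. The strongly acidic medium could also move the C14=C15 bond into conjugation, or add HI to it, while the coupling proceeds. The fallback sets out from 11 and 12.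
- The same three components are joined without a chiral catalyst under MgI2 promotion (CH2Cl2, 0 °C). This gives racemic ethyl (2Z)-2-(1-hydroxy-4-methylpent-3-enyl)-3-iodoprop-2-enoate F1.
- Dess–Martin periodinane oxidises it to ethyl (2Z)-2-(iodomethylidene)-6-methyl-3-oxohept-5-enoate F2.
- A Corey–Bakshi–Shibata reduction (catecholborane, (S)-B-methyl oxazaborolidine, toluene, −78 °C), with the branched alkenyl flank as the large group, sets C12 by hydride delivery instead of C–C bond formation. It comes back to the route at 15.

**Step 9.** The most likely failures are base-induced retro-aldol cleavage or Z-to-E drift of the electron-poor beta-iodoacrylate. Loss of the alkyl borane by protodeboronation or beta-hydride elimination could also occur before transmetalation, because the electrophile is both base-sensitive and chelating. The fallback sets out from 15 and removes the acrylate before the union.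
- i-Bu2AlH gives (2E,3R)-2-(iodomethylidene)-6-methylhept-5-ene-1,3-diol F3.
- 2,2-Dimethoxypropane with pyridinium tosylate gives (4R,5E)-5-(iodomethylidene)-2,2-dimethyl-4-(3-methylbut-2-enyl)-1,3-dioxane F4.
- Coupling of this unactivated, ring-locked alkenyl iodide with 16 under zerovalent palladium gives (4R,5E)-5-[(4E,8E)-10-(2,5-dimethoxy-3-methylphenyl)-4,8-dimethyldeca-4,8-dienylidene]-2,2-dimethyl-4-(3-methylbut-2-enyl)-1,3-dioxane F5.
- Aqueous acetic acid returns to the route at 18.

**Step 11.** The most likely failures are over-oxidation of the two allylic alcohols by excess tetravalent cerium and acid-promoted ionisation at C12, which would cause racemisation, allylic transposition or ring closure onto neighbouring alkenes. The cause is that the medium is both oxidising and strongly acidic. The fallback sets out from 18.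
- Anodic oxidation (Pt anode, KOH, MeOH, 0 °C, constant current) is a two-electron process in basic methanol at a potential well below that of the alkenes. It gives the quinone bis(dimethyl ketal) (2E,6E,10E,12R)-11-(hydroxymethyl)-3,7,15-trimethyl-1-(3,3,6,6-tetramethoxy-5-methylcyclohexa-1,4-dienyl)hexadeca-2,6,10,14-tetraen-12-ol F6.
- Brief hydrolysis with dilute aqueous oxalic acid in THF comes back at 19.

**Step 4.** The most likely failures are poor site selectivity, with attack at the C3 methyl group or at the doubly activated C1 methylene. Partial over-oxidation and incomplete conversion are also possible, since all allylic positions compete for the same ene reaction. The fallback sets out from 6. Cross-metathesis with methacrolein (second-generation Hoveyda–Grubbs catalyst, CH2Cl2, 40 °C) exchanges the isopropylidene end for the E-configured 2-methylpropenal end. It comes back at 8, by-passing 7, and makes no new compound.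

## Further compounds

F1 | step 8 | racemic ethyl (2Z)-2-(1-hydroxy-4-methylpent-3-enyl)-3-iodoprop-2-enoate | CC(C)=CCC(O)/C(=C/I)C(=O)OCC
F2 | step 8 | ethyl (2Z)-2-(iodomethylidene)-6-methyl-3-oxohept-5-enoate | CC(C)=CCC(=O)/C(=C/I)C(=O)OCC
F3 | step 9 | (2E,3R)-2-(iodomethylidene)-6-methylhept-5-ene-1,3-diol | CC(C)=CC[C@@H](O)/C(=C/I)CO
F4 | step 9 | (4R,5E)-5-(iodomethylidene)-2,2-dimethyl-4-(3-methylbut-2-enyl)-1,3-dioxane | CC(C)=CC[C@H]1OC(C)(C)OC/C1=C\I
F5 | step 9 | (4R,5E)-5-[(4E,8E)-10-(2,5-dimethoxy-3-methylphenyl)-4,8-dimethyldeca-4,8-dienylidene]-2,2-dimethyl-4-(3-methylbut-2-enyl)-1,3-dioxane | CC(C)=CC[C@H]1OC(C)(C)OC/C1=C\CC/C(C)=C/CC/C(C)=C/Cc1cc(OC)cc(C)c1OC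
F6 | step 11 | (2E,6E,10E,12R)-11-(hydroxymethyl)-3,7,15-trimethyl-1-(3,3,6,6-tetramethoxy-5-methylcyclohexa-1,4-dienyl)hexadeca-2,6,10,14-tetraen-12-ol | CC(C)=CC[C@@H](O)/C(=C/CC/C(C)=C/CC/C(C)=C/CC1=CC(OC)(OC)C=C(C)C1(OC)OC)CO
F0 | step 4 | none | none
A1 | alternative 1 | tert-butyl{[(2E,6E,10E)-12-(2,5-dimethoxy-3-methylphenyl)-2-iodo-6,10-dimethyldodeca-2,6,10-trienyl]oxy}dimethylsilane | I/C(=C/CC/C(C)=C/CC/C(C)=C/Cc1cc(OC)cc(C)c1OC)CO[Si](C)(C)C(C)(C)C
A2 | alternative 1 | (2E,6E,10E,12R)-11-[(tert-butyldimethylsilyloxy)methyl]-1-(2,5-dimethoxy-3-methylphenyl)-3,7,15-trimethylhexadeca-2,6,10,14-tetraen-12-ol | CC(C)=CC[C@@H](O)/C(=C/CC/C(C)=C/CC/C(C)=C/Cc1cc(OC)cc(C)c1OC)CO[Si](C)(C)C(C)(C)C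
A3 | alternative 2 | (2E,6E,10E)-12-(2,5-dimethoxy-3-methylphenyl)-6,10-dimethyl-2-[(2-methylbut-3-en-2-yloxy)methyl]dodeca-2,6,10-trien-1-ol | C=CC(C)(C)OC/C(=C/CC/C(C)=C/CC/C(C)=C/Cc1cc(OC)cc(C)c1OC)CO
A4 | alternative 3 | (4R)-2,2-dimethyl-4-(3-methylbut-2-enyl)-1,3-dioxan-5-one | CC(C)=CC[C@H]1OC(C)(C)OCC1=O
A5 | alternative 3 | [(4E,8E)-10-(2,5-dimethoxy-3-methylphenyl)-4,8-dimethyldeca-4,8-dienyl]triphenylphosphonium iodide | [I-].c1ccccc1[P+](c1ccccc1)(c1ccccc1)CCC/C(C)=C/CC/C(C)=C/Cc1cc(OC)cc(C)c1OC
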